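Gmelinol hides an aldol retron. The tertiary C3a–OH and the benzylic C6–O stand 1,3 across the ring-fusion bond C3a–C6a, which both oxolane rings share. This bond is closed by a Pd(OAc)2-catalysed acetoxypalladation/carbonyl-insertion cyclization of an acyclic aryl alkynyl ketone. That precursor is the propargyl ether of an α-acetoxy ketone whose only stereocentre is C3. One operation closes ring A, builds the C3a carbinol under control of C3, and loads C6 with oxygen at the ketone level as an enol acetate. Deacetylation then folds ring B as a hemiketal. Hydride attack on its oxocarbenium ion from the convex face sets the endo aryl group at C6.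

Key step: step 6

Remark on locants: the furo[3,4-c]furan numbering of the target is used for all intermediates. C3 and C6 carry the aryl groups, C3a the OH, C6a the H. Ring A = C1/O2/C3/C3a/C6a and ring B = C4/O5/C6/C6a/C3a. Aryl = 3,4-dimethoxyphenyl.
Remark on chemistry (assumption): (E)-3,4-dimethoxycinnamyl alcohol is taken as a catalogue compound.

Step 1
Reactants: 1 4-iodo-1,2-dimethoxybenzene; 2 prop-2-yn-1-ol
Product: 3 3-(3,4-dimethoxyphenyl)prop-2-yn-1-ol
Conditions: PdCl2(PPh3)2 (2 mol %), CuI (4 mol %), Et3N, THF, rt
Reagents that add atoms: none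
Why: Sonogashira coupling of an aryl iodide with a terminal alkyne tolerates the free propargylic OH and creates no stereocentre.

Step 2
Reactants: 4 (E)-3-(3,4-dimethoxyphenyl)prop-2-en-1-ol
Product: 5 [(2S,3S)-3-(3,4-dimethoxyphenyl)oxiran-2-yl]methanol
Conditions: Ti(OiPr)4 (10 mol %), L-(+)-diisopropyl tartrate (12 mol %), t-BuOOH, 4 Å MS, CH2Cl2, −25 °C; non-acidic work-up
Reagents that add atoms: tert-butyl hydroperoxide, CC(C)(C)OO
Why: Sharpless asymmetric epoxidation of an (E)-allylic alcohol, in which the L-(+)-tartrate/titanium complex delivers oxygen to the alkene face that gives the (2S,3S)-epoxide and so fixes the absolute configuration of the whole route.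

Step 3
Reactants: 5 [(2S,3S)-3-(3,4-dimethoxyphenyl)oxiran-2-yl]methanol; 3 3-(3,4-dimethoxyphenyl)prop-2-yn-1-ol
Product: 6 (2S,3R)-3-(3,4-dimethoxyphenyl)-3-{[3-(3,4-dimethoxyphenyl)prop-2-yn-1-yl]oxy}propane-1,2-diol
Conditions: 3 (3 equiv, excess recovered), Eu(OTf)3 (10 mol %), 2,6-di-tert-butyl-4-methylpyridine (20 mol %), CH2Cl2, 0 °C to rt
Reagents that add atoms: none
Why: Lewis acid-catalysed alcoholysis of a 2,3-epoxy alcohol, in which chelation by Eu(OTf)3 and benzylic activation direct alcohol 3 to the benzylic carbon (C3) and backside attack inverts it to the (R)-ether of the target, any retention product being a separable diastereomer because C3a is still stereogenic.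

Step 4
Reactants: 6 (2S,3R)-diol
Product: 7 (2S,3R)-3-(3,4-dimethoxyphenyl)-3-{[3-(3,4-dimethoxyphenyl)prop-2-yn-1-yl]oxy}-2-hydroxypropyl acetate
Conditions: AcCl (1.1 equiv), 2,4,6-collidine (2 equiv), CH2Cl2, −78 °C
Reagents that add atoms: acetyl chloride, CC(=O)Cl
Why: Kinetically selective O-acylation takes the unhindered primary hydroxyl, leaves the flanked secondary OH free and touches no stereocentre.

Step 5
Reactants: 7 hydroxy acetate
Product: 8 (3R)-3-(3,4-dimethoxyphenyl)-3-{[3-(3,4-dimethoxyphenyl)prop-2-yn-1-yl]oxy}-2-oxopropyl acetate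
Conditions: Dess–Martin periodinane (1.3 equiv), CH2Cl2, 0 °C to rt
Reagents that add atoms: none
Why: Dess–Martin oxidation is non-basic, so the carbinol becomes the ketone without enolisation towards the adjacent benzylic ether stereocentre C3, and the alkyne, acetate and veratryl rings are inert.

Step 6
Reactants: 8 alkynyl α-acetoxy ketone
Product: 9 [(2R,3S,4E)-4-[acetoxy(3,4-dimethoxyphenyl)methylidene]-2-(3,4-dimethoxyphenyl)-3-hydroxyoxolan-3-yl]methyl acetate
Conditions: Pd(OAc)2 (5 mol %), 2,2'-bipyridine (6 mol %), AcOH/1,4-dioxane (1:4), 60 °C, N2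
Reagents that add atoms: acetic acid, CC(=O)O
Why: The bipyridine-ligated Pd(OAc)2 binds the alkyne, external acetate adds anti to the aryl-bearing carbon (future C6) and leaves a vinyl–palladium bond on the propargylic alkyne carbon (future C6a), the ketone inserts into this bond, and acetic acid protonates the palladium alkoxide, so the metal stays divalent palladium throughout. This is the known acetoxypalladation-initiated cyclization of alkynes tethered to aldehydes or ketones through a propargyl ether, applied here to a more electrophilic α,α'-dioxygenated ketone. Ring A closes by forming C3a–C6a, 5-exo-dig at the alkyne and 5-exo-trig at the carbonyl. The only new stereocentre, C3a, is controlled by C3: in the envelope-like insertion transition state the C3 aryl group sits pseudo-equatorial and the CH2OAc branch takes the position trans to it, which should put the new OH cis to that aryl group as in the target, while anti addition fixes the E enol acetate. The electron-rich aryl group and the inductive pull of the propargylic oxygen secure acetate attack at C6, and the bidentate nitrogen ligand and the activated ketone favour insertion over protonolysis of the vinyl–palladium bond. The enol acetate stores C6 at the ketone level without ever forming a free enolate beside the β-oxygen substituents or needing a base that could epimerise C3.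

Step 7
Reactants: 9 enol acetate
Product: 11 bicyclic hemiketal (6-hydroxygmelinol; C3 R, C3a S, cis ring fusion, C6 anomers), via keto diol 10 (not isolated)
Conditions: K2CO3 (0.3 equiv), MeOH, 0 °C
Reagents that add atoms: none
Why: Zemplén-type transesterification frees the enol and the primary alcohol, the enol is protonated at C6a from the face of the small C3a–OH (and C6a can still equilibrate under the mild base), so the aroyl group ends cis to CH2OH and keto diol 10 closes ring B as the cis-fused hemiketal 11.

Step 8
Reactants: 11 bicyclic hemiketal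
Product: 13 (+)-gmelinol, (3R,3aS,6R,6aR)-3,6-bis(3,4-dimethoxyphenyl)tetrahydro-1H,3H-furo[3,4-c]furan-3a-ol, via oxocarbenium ion 12 (not isolated)
Conditions: Et3SiH (5 equiv), BF3·OEt2 (1.5 equiv, promoter), CH2Cl2, −78 °C; Et3N quench at −78 °C
Reagents that add atoms: none
Why: Ionic hemiketal reduction as used for C-aryl glycosides, in which oxocarbenium ion 12 of the cis-fused bicycle should accept hydride only from its convex face, placing H-6 exo and the aryl group endo (6R), while the low temperature prevents acid epimerisation of the two benzylic ethers.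

Compound list
1 | 4-iodo-1,2-dimethoxybenzene | COc1ccc(I)cc1OC | starting material
2 | prop-2-yn-1-ol | C#CCO | starting material
3 | 3-(3,4-dimethoxyphenyl)prop-2-yn-1-ol | COc1ccc(C#CCO)cc1OC | intermediate
4 | (E)-3-(3,4-dimethoxyphenyl)prop-2-en-1-ol | COc1ccc(/C=C/CO)cc1OC | starting material
5 | [(2S,3S)-3-(3,4-dimethoxyphenyl)oxiran-2-yl]methanol | OC[C@@H]1O[C@H]1c2ccc(OC)c(OC)c2 | intermediate
6 | (2S,3R)-3-aryl-3-(3-arylprop-2-ynyloxy)propane-1,2-diol | COc1ccc([C@@H](OCC#Cc2ccc(OC)c(OC)c2)[C@@H](O)CO)cc1OC | intermediate
7 | (2S,3R)-3-aryl-3-(3-arylprop-2-ynyloxy)-2-hydroxypropyl acetate | COc1ccc([C@@H](OCC#Cc2ccc(OC)c(OC)c2)[C@@H](O)COC(C)=O)cc1OC | intermediate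
8 | (3R)-3-aryl-3-(3-arylprop-2-ynyloxy)-2-oxopropyl acetate | COc1ccc([C@@H](OCC#Cc2ccc(OC)c(OC)c2)C(=O)COC(C)=O)cc1OC | intermediate
9 | (2R,3S,4E)-enol acetate of ring A (OH cis to the C3 aryl group, OAc anti to C3a) | COc1ccc([C@H]2OC/C(=C(\OC(C)=O)c3ccc(OC)c(OC)c3)[C@]2(O)COC(C)=O)cc1OC | intermediate
10 | (2R,3S,4S)-4-aroyl-2-aryl-3-(hydroxymethyl)oxolan-3-ol (aroyl cis to CH2OH) | COc1ccc([C@H]2OC[C@H](C(=O)c3ccc(OC)c(OC)c3)[C@]2(O)CO)cc1OC | intermediate
11 | bicyclic hemiketal, 6-hydroxygmelinol (C6 anomers) | COc1ccc([C@H]2OC[C@@H]3C(O)(c4ccc(OC)c(OC)c4)OC[C@]23O)cc1OC | intermediate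
12 | C6 oxocarbenium ion of the cis-fused bicycle | COc1ccc([C@H]2OC[C@@H]3C(c4ccc(OC)c(OC)c4)=[O+]C[C@]23O)cc1OC | intermediate
13 | (+)-gmelinol | COc1ccc([C@H]2OC[C@@H]3[C@H](c4ccc(OC)c(OC)c4)OC[C@]23O)cc1OC | target

Total step count: 8. Longest linear sequence: 7 steps (4 to 13, steps 2–8).

Steps most likely to fail

1. Step 6. Four processes threaten this step.
- The vinyl–palladium bond may be protonated before the ketone inserts.
- The doubly activated tertiary allylic alcohol of the product may ionise in warm acetic acid.
- The ketone may enolise slowly towards C3, which would erode enantiopurity.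
- Facial selectivity at the carbonyl may be poor.

The fallback sets out from 8 and comes back at 11. The alkyne of 8 is oxidised with 8-methylquinoline N-oxide under (Ph3P)AuNTf2 catalysis (α-oxo gold carbene, then 1,2-hydride shift) to the (E)-β-alkoxy enone F1. Conjugate reduction of F1 with [(Ph3P)CuH]6 in toluene at low temperature gives a regiodefined copper enolate. This enolate closes the same C3a–C6a bond in a reductive aldol cyclization to the aroyl oxolane acetate F2. The chelated transition state should place the aroyl group of F2 cis to the C3a–OH. K2CO3 in MeOH then removes the acetate and equilibrates C6a through the enol, so that the material drains into hemiketal 11.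

2. Step 8. Three processes threaten this step.
- The oxocarbenium ion may lose H-6a and the resulting enol ether may dehydrate towards a furan.
- The open keto form may be over-reduced.
- The benzylic ethers may epimerise under acid.

The fallback sets out from 11 and comes back at 13, and it avoids any cation at C6. Evans–Saksena reduction (Me4NBH(OAc)3, MeCN/AcOH, −20 °C) acts on the open form. Hydride is delivered internally from the borate at C3a–OH through a chair with the aryl group equatorial, which should give the (6R)-triol F3. TsCl in pyridine sulfonylates the primary hydroxyl to the primary tosylate F4. NaH in THF then closes ring B by a Williamson displacement at C4, which leaves the C6–O bond and its configuration untouched and gives 13.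

3. Step 3. Three processes threaten this step.
- The electron-rich benzylic epoxide may ionise ahead of attack, with loss of inversion fidelity.
- It may rearrange by hydride shift.
- It may be opened by the hydroxyl of a second epoxy alcohol.

The fallback sets out from 4 and 3 and comes back at 8, and it sets C3 by asymmetric catalysis instead of epoxide opening.
- Alcohol 4 is converted with ClCO2Me and pyridine into the cinnamyl methyl carbonate F5.
- Iridium-catalysed asymmetric allylic etherification follows, using [Ir(cod)Cl]2, a chiral binaphthol-derived phosphoramidite, and the alkoxide of 3 made with n-BuLi and CuI. It gives the branched (S)-allyl ether F6, which has the same spatial arrangement at C3 as 8.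
- OsO4 (cat.) with N-methylmorpholine N-oxide dihydroxylates only the vinyl group to the C3a-epimeric diols F7.
- AcCl and collidine give the primary monoacetates F8.
- Dess–Martin oxidation erases C3a and converges both epimers on 8.

Further compounds
F1 | step 6 | (3R)-3-aryl-3-{[(E)-3-aryl-3-oxoprop-1-enyl]oxy}-2-oxopropyl acetate | COc1ccc([C@@H](O/C=C/C(=O)c2ccc(OC)c(OC)c2)C(=O)COC(C)=O)cc1OC
F2 | step 6 | [4-aroyl-2-aryl-3-hydroxyoxolan-3-yl]methyl acetate, aroyl cis to OH | COc1ccc([C@H]2OC[C@@H](C(=O)c3ccc(OC)c(OC)c3)[C@]2(O)COC(C)=O)cc1OC
F3 | step 8 | (6R)-triol: 2-aryl-4-[(R)-aryl(hydroxy)methyl]-3-(hydroxymethyl)oxolan-3-ol | COc1ccc([C@H]2OC[C@H]([C@@H](O)c3ccc(OC)c(OC)c3)[C@]2(O)CO)cc1OC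
F4 | step 8 | primary p-toluenesulfonate of F3 | COc1ccc([C@H]2OC[C@H]([C@@H](O)c3ccc(OC)c(OC)c3)[C@]2(O)COS(=O)(=O)c4ccc(C)cc4)cc1OC
F5 | step 3 | (E)-3-(3,4-dimethoxyphenyl)allyl methyl carbonate | COC(=O)OC/C=C/c1ccc(OC)c(OC)c1
F6 | step 3 | (S)-1-aryl-1-(3-arylprop-2-ynyloxy)prop-2-ene | COc1ccc([C@@H](OCC#Cc2ccc(OC)c(OC)c2)C=C)cc1OC
F7 | step 3 | (3R)-3-aryl-3-(3-arylprop-2-ynyloxy)propane-1,2-diol, both C2 epimers | COc1ccc([C@@H](OCC#Cc2ccc(OC)c(OC)c2)C(O)CO)cc1OC
F8 | step 3 | primary monoacetate of F7, both C2 epimers | COc1ccc([C@@H](OCC#Cc2ccc(OC)c(OC)c2)C(O)COC(C)=O)cc1OC
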